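A leftover of free monomer was what I had to reckon with before deciding whether the next run should stop at 20 s again or stand longer on the same charge.

free monomer 0.50 mM; pre-initiator 1.0 µM; time 20 s

* average number of monomer units in a chain (chains begun, living or dead) at 20 s
* part of the free monomer that has reacted at 20 s

Living ends add free monomer with rate constant 56000 M⁻¹ s⁻¹ and give it back at 11 s⁻¹ per unit of c(living end), whatever c(free monomer) is. Net growth is therefore zero at c(free monomer) = 0.196 mM, the leftover, usually called the equilibrium monomer concentration. From 0.50 mM charged, that allows a ceiling of 60.7% reacted.

How far the flask gets depends on its living ends. The sum c(pre-initiator) + c(initiator) + c(living end) stays at 1.0 µM. Initiator has a half-life of 0.87 s, shorter than the 7.4 s of pre-initiator, so I let living ends follow the pre-initiator lost, with a lag of 1.25 s. The excess of free monomer over the leftover then shrinks by the exponential of minus an exposure, the growth constant times the time integral of c(living end). At 20 s I made this exposure 0.556. That gave 25.9% reacted on 0.829 µM of chains, an average of 156 units. This was 42.7% of the ceiling, so I decided to charge the same and let the next run stand longer.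

The forecast, which also held that “Initiator is consumed quickly”, gave 158 and 25.8%, against my 156 and 25.9%.

The flask gave an average of 158 units and 25.9% reacted.

    free monomer + living end → monomer in chains + living end, rate k1*[living end]*[free monomer] (k1 = 56000 M⁻¹ s⁻¹)
    pre-initiator → initiator (k2 = 0.094 s⁻¹)
    monomer in chains + living end → free monomer + living end, rate k3*[living end] as long as [monomer in chains] is above zero (k3 = 11 s⁻¹)
    free monomer + initiator → living end + monomer in chains (k4 = 1600 M⁻¹ s⁻¹)

At 20.0 s this flask still held 74.1% of its free monomer, above the leftover's 39.2%. The back step and the time allowed act together as part of the reason for its average: without the back step it is 261, and at 200 s it is 304.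

On the neighbour flask read at 80 s, the same exposure comes to 3.81, which gives 59.4% reacted, close under the ceiling. The computed value there is 59.4%.

(The numbers of this flask are made up; no experiment stands behind them.)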